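A direct plan would attach a finished chain to a bought arene: two C15 halves from (2E,6E)-farnesol A1, one of them its silyl ether A2 oxidised at the tail, would be joined to hexaprenyl phenyl sulfone A3, whose α-lithio anion would add to quinone monoketal A4; aromatisation to sulfonyl phenol A5, desulfonylation and oxidation would follow. Its weakest steps would be the SeO2 oxidation of the tail methyl group of A2 (three similar olefins, so it would be stopped early and most material would be lost at the outset), the conjugate addition of the A3 anion to A4 (α against γ and 1,4 against 1,2 attack on an acid-labile ketal), and the PdCl2(dppp)/LiBHEt3 desulfonylation of A5 (the olefin beside the ring could migrate or be reduced).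

The quinone ring is built last, around a finished all-E C30 chain (ring numbering: C1=O lies between C2–OMe and C6–chain). Photochemical Wolff rearrangement of α-diazo enone 19 gives a vinylketene that takes up methoxyacetylene (Danheiser benzannulation): one operation forms ring bonds C1–C6, C1–C2, C3–C4 and C4–C5 and places, by mechanism alone, the C2 methoxy group meta to the C4 oxygen with H at C3, next to the C5-methyl/C6-chain pair; C1 is oxygenated afterwards. The chain grows by Cp2ZrCl2-catalysed methylalumination of terminal alkynes, each cycle setting one E-olefin, and the last alkenylalane is coupled directly to the ring precursor. Tail oxidation, sulfonyl anions and desulfonylation have no counterpart.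

Key step: step 11

Assumption: all-E geranylgeraniol (1) is taken as a catalogue compound, and the geometry of the ethylidene bond in 16 to 19 is left open because that bond ends up inside the arene.

In names below, "hexaprenyl" means (2E,6E,10E,14E,18E)-3,7,11,15,19,23-hexamethyltetracosa-2,6,10,14,18,22-hexaen-1-yl.

Step 1
Reactants: 1 (2E,6E,10E)-geranylgeraniol
Product: 2 (2E,6E,10E)-geranylgeranyl bromide
Conditions: PBr3 (0.4 equiv), Et2O, −10 to 0 °C, dark; used crude
Reagents that add atoms: phosphorus tribromide, BrP(Br)Br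
Why: SN2 displacement on the phosphite ester of a primary allylic alcohol at low temperature should give the primary bromide without allylic transposition, so the 2E geometry is kept.

Step 2
Reactants: 2 (2E,6E,10E)-geranylgeranyl bromide
Product: 4 (5E,9E,13E)-6,10,14,18-tetramethylnonadeca-5,9,13,17-tetraen-1-yne, via silyl alkyne 3 (not isolated)
Conditions: MeC≡CSiMe3, n-BuLi, THF, −78 °C; then 2, −78 to −20 °C; then K2CO3, MeOH, rt
Reagents that add atoms: 1-(trimethylsilyl)propyne, CC#C[Si](C)(C)C
Why: Propargylic alkylation, in which the lithiated silylpropyne attacks the primary allylic bromide by SN2 through its CH2 terminus (the silyl group disfavours allenic coupling), followed by methanolysis of the alkynyl–silicon bond; no olefin is touched.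

Step 3
Reactants: 4 (5E,9E,13E)-6,10,14,18-tetramethylnonadeca-5,9,13,17-tetraen-1-yne
Product: 7 (2E,6E,10E,14E)-geranylfarnesol, via alkenylalane 5 (not isolated), via lithium alanate 6 (not isolated)
Conditions: Me3Al (2 equiv), Cp2ZrCl2 (0.25 equiv), CH2Cl2, 0 °C to rt; volatiles removed in vacuo; n-BuLi, hexane/THF, −78 °C; (CH2O)n, to rt; aq. work-up
Reagents that add atoms: trimethylaluminium, C[Al](C)C; formaldehyde (as paraformaldehyde), C=O
Why: Negishi carboalumination adds CH3 and Al syn across the terminal alkyne with Al on the terminal carbon, which fixes the new trisubstituted olefin as E, and the derived alanate is hydroxymethylated by formaldehyde with retention.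

Step 4
Reactants: 7 (2E,6E,10E,14E)-geranylfarnesol
Product: 8 (2E,6E,10E,14E)-geranylfarnesyl bromide
Conditions: PBr3 (0.4 equiv), Et2O, −10 to 0 °C, dark; used crude
Reagents that add atoms: phosphorus tribromide, BrP(Br)Br
Why: The same SN2 bromination of a primary allylic alcohol through its phosphite ester as in step 1, with retention of the 2E geometry.

Step 5
Reactants: 8 (2E,6E,10E,14E)-geranylfarnesyl bromide
Product: 10 (5E,9E,13E,17E)-6,10,14,18,22-pentamethyltricosa-5,9,13,17,21-pentaen-1-yne, via silyl alkyne 9 (not isolated)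
Conditions: MeC≡CSiMe3, n-BuLi, THF, −78 °C; then 8, −78 to −20 °C; then K2CO3, MeOH, rt
Reagents that add atoms: 1-(trimethylsilyl)propyne, CC#C[Si](C)(C)C
Why: The same propargylic SN2 alkylation and methanolytic desilylation as in step 2.

Step 6
Reactants: 11 methyl vinyl ketone; 12 acetaldehyde
Product: 13 4-hydroxy-3-methylidenepentan-2-one (racemic)
Conditions: DABCO (0.15 equiv), dioxane/H2O 1:1, 0 °C to rt
Reagents that add atoms: none
Why: Morita–Baylis–Hillman reaction, in which the DABCO-derived zwitterionic enolate of the enone adds to the aldehyde and the amine is expelled; the carbinol centre is racemic and disappears in step 8.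

Step 7
Reactants: 13 4-hydroxy-3-methylidenepentan-2-one
Product: 14 3-methylidene-4-oxopentan-2-yl acetate (racemic)
Conditions: Ac2O, Et3N, DMAP (cat.), CH2Cl2, 0 °C
Reagents that add atoms: acetic anhydride, CC(=O)OC(C)=O
Why: DMAP-catalysed acylation of the secondary allylic alcohol; an allylic shift of the acetate would be harmless because both isomers lead to the same allyl–palladium species.

Step 8
Reactants: 10 (5E,9E,13E,17E)-6,10,14,18,22-pentamethyltricosa-5,9,13,17,21-pentaen-1-yne; 14 3-methylidene-4-oxopentan-2-yl acetate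
Product: 16 3-hexaprenylpent-3-en-2-one (E/Z mixture at the ethylidene bond), via alkenylalane 15 (not isolated)
Conditions: 10, Me3Al (2 equiv), Cp2ZrCl2 (0.25 equiv), CH2Cl2, 0 °C to rt; volatiles removed in vacuo; then 14 (1.2 equiv), Pd(PPh3)4 (5 mol %), THF, 0 °C to rt
Reagents that add atoms: trimethylaluminium, C[Al](C)C
Why: Negishi carboalumination sets the last chain olefin (C2'=C3') as E by syn addition, and in the following alkenyl–allyl cross-coupling zerovalent palladium ionises the acetate to a 2-acetyl-π-allyl complex that receives the alkenyl group at its CH2 terminus with retention of the alkenyl geometry.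

Step 9
Reactants: 16 3-hexaprenylpent-3-en-2-one
Product: 19 1-diazo-3-hexaprenylpent-3-en-2-one, via lithium enolate 17 (not isolated), via trifluoroacetyl diketone 18 (not isolated)
Conditions: LiN(SiMe3)2, THF, −78 °C; CF3CO2CH2CF3; aq. HCl work-up; then MsN3, Et3N, H2O (1 equiv), MeCN, rt
Reagents that add atoms: methanesulfonyl azide, CS(=O)(=O)N=[N+]=[N-]
Why: Detrifluoroacetylative (Regitz-type) diazo transfer: kinetic deprotonation at the acetyl CH3, Claisen trifluoroacetylation and diazo transfer with loss of the trifluoroacetyl group, a sequence suited to α,β-unsaturated methyl ketones.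

Step 10
Reactants: 20 chloroacetaldehyde dimethyl acetal
Product: 22 methoxyacetylene, via sodium methoxyacetylide 21 (not isolated)
Conditions: NaNH2 (3.1 equiv), liquid NH3, −35 °C; then cold brine, −70 °C; distilled (low-boiling), stored cold
Reagents that add atoms: none
Why: Two base-induced eliminations (of methanol, then of HCl) from the chloroacetal give the alkynyl ether as its sodium alkynide, which is protonated on quenching.

Step 11
Reactants: 19 1-diazo-3-hexaprenylpent-3-en-2-one; 22 methoxyacetylene
Product: 27 5-methoxy-2-methyl-3-hexaprenylphenol, via vinylketene 23 (not isolated), via cyclobutenone 24 (not isolated), via dienylketene 25 (not isolated), via cyclohexadienone 26 (not isolated)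
Conditions: 22 (3 equiv), ClCH2CH2Cl, hν (254 nm, sealed quartz tube), 5 °C; then 80 °C, dark
Reagents that add atoms: none
Why: Photochemical Wolff rearrangement (1,2-shift of the alkenyl group with loss of N2) turns 19 into vinylketene 23, whose ketene C=C adds methoxyacetylene in a [2+2] cycloaddition, the nucleophilic CH carbon of the ynol ether bonding to the ketene carbonyl carbon, to give cyclobutenone 24; 4π electrocyclic opening gives dienylketene 25, 6π electrocyclic closure gives dienone 26, and tautomerisation gives phenol 27. This is the Danheiser benzannulation in its diazo ketone version, known for α-diazo enones with alkoxyalkynes. The benzene ring is closed by 6π electrocyclisation of the ketene carbon onto the methyl-bearing alkene terminus, after the [2+2]/4π sequence has inserted the two alkyne carbons between the ketene carbons. No stereocentre is created: the sp3 centres of 24 and 26 are transient and the geometry of the ethylidene bond is erased on aromatisation. The step needs regioselectivity only in the [2+2] event, which the polarisation of the ynol ether secures (methoxy meta to hydroxyl, H between them), and chemoselectivity over the chain olefins, which are isolated trisubstituted alkenes that neither absorb at 254 nm nor compete with an ynol ether for a ketene. An excess of the alkyne in a closed vessel should keep capture faster than ketene dimerisation.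

Step 12
Reactants: 27 5-methoxy-2-methyl-3-hexaprenylphenol
Product: 28 2-methoxy-5-methyl-6-hexaprenylcyclohexa-2,5-diene-1,4-dione (target)
Conditions: (KSO3)2NO (Fremy's salt, 2.5 equiv), KH2PO4 buffer, acetone/H2O, 0 °C to rt
Reagents that add atoms: potassium nitrosodisulfonate, [K+].[K+].[O]N(S(=O)(=O)[O-])S(=O)(=O)[O-]
Why: Teuber oxidation, in which one nitrosodisulfonate radical removes the phenolic hydrogen and a second adds at the free para carbon (C4 of 27, between chain and methoxy group) before imidodisulfonate is lost to give the para-quinone; isolated trisubstituted olefins are inert to this radical.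

**Compound list**

1 | (2E,6E,10E)-geranylgeraniol, (2E,6E,10E)-3,7,11,15-tetramethylhexadeca-2,6,10,14-tetraen-1-ol | OC/C=C(\C)CC/C=C(\C)CC/C=C(\C)CCC=C(C)C | starting material
2 | (2E,6E,10E)-geranylgeranyl bromide | BrC/C=C(\C)CC/C=C(\C)CC/C=C(\C)CCC=C(C)C | intermediate
3 | trimethyl[(5E,9E,13E)-6,10,14,18-tetramethylnonadeca-5,9,13,17-tetraen-1-yn-1-yl]silane (not isolated) | C[Si](C)(C)C#CCC/C=C(\C)CC/C=C(\C)CC/C=C(\C)CCC=C(C)C | intermediate
4 | (5E,9E,13E)-6,10,14,18-tetramethylnonadeca-5,9,13,17-tetraen-1-yne | C#CCC/C=C(\C)CC/C=C(\C)CC/C=C(\C)CCC=C(C)C | intermediate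
5 | dimethyl[(1E,5E,9E,13E)-2,6,10,14,18-pentamethylnonadeca-1,5,9,13,17-pentaen-1-yl]alumane (not isolated) | C[Al](C)/C=C(\C)CC/C=C(\C)CC/C=C(\C)CC/C=C(\C)CCC=C(C)C | intermediate
6 | lithium butyl(dimethyl)[(1E,5E,9E,13E)-2,6,10,14,18-pentamethylnonadeca-1,5,9,13,17-pentaen-1-yl]aluminate (not isolated) | [Li+].CCCC[Al-](C)(C)/C=C(\C)CC/C=C(\C)CC/C=C(\C)CC/C=C(\C)CCC=C(C)C | intermediate
7 | (2E,6E,10E,14E)-geranylfarnesol, (2E,6E,10E,14E)-3,7,11,15,19-pentamethylicosa-2,6,10,14,18-pentaen-1-ol | OC/C=C(\C)CC/C=C(\C)CC/C=C(\C)CC/C=C(\C)CCC=C(C)C | intermediate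
8 | (2E,6E,10E,14E)-geranylfarnesyl bromide | BrC/C=C(\C)CC/C=C(\C)CC/C=C(\C)CC/C=C(\C)CCC=C(C)C | intermediate
9 | trimethyl[(5E,9E,13E,17E)-6,10,14,18,22-pentamethyltricosa-5,9,13,17,21-pentaen-1-yn-1-yl]silane (not isolated) | C[Si](C)(C)C#CCC/C=C(\C)CC/C=C(\C)CC/C=C(\C)CC/C=C(\C)CCC=C(C)C | intermediate
10 | (5E,9E,13E,17E)-6,10,14,18,22-pentamethyltricosa-5,9,13,17,21-pentaen-1-yne | C#CCC/C=C(\C)CC/C=C(\C)CC/C=C(\C)CC/C=C(\C)CCC=C(C)C | intermediate
11 | methyl vinyl ketone (but-3-en-2-one) | CC(=O)C=C | starting material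
12 | acetaldehyde | CC=O | starting material
13 | 4-hydroxy-3-methylidenepentan-2-one (racemic) | CC(O)C(=C)C(C)=O | intermediate
14 | 3-methylidene-4-oxopentan-2-yl acetate (racemic) | CC(=O)OC(C)C(=C)C(C)=O | intermediate
15 | dimethyl[(1E,5E,9E,13E,17E)-2,6,10,14,18,22-hexamethyltricosa-1,5,9,13,17,21-hexaen-1-yl]alumane (not isolated) | C[Al](C)/C=C(\C)CC/C=C(\C)CC/C=C(\C)CC/C=C(\C)CC/C=C(\C)CCC=C(C)C | intermediate
16 | 3-hexaprenylpent-3-en-2-one (ethylidene bond E/Z, chain all-E) | CC=C(C/C=C(\C)CC/C=C(\C)CC/C=C(\C)CC/C=C(\C)CC/C=C(\C)CCC=C(C)C)C(C)=O | intermediate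
17 | lithium enolate of 16 at the acetyl carbon (not isolated) | CC=C(C/C=C(\C)CC/C=C(\C)CC/C=C(\C)CC/C=C(\C)CC/C=C(\C)CCC=C(C)C)C(=C)O[Li] | intermediate
18 | 1,1,1-trifluoro-5-hexaprenylhept-5-ene-2,4-dione (not isolated) | CC=C(C/C=C(\C)CC/C=C(\C)CC/C=C(\C)CC/C=C(\C)CC/C=C(\C)CCC=C(C)C)C(=O)CC(=O)C(F)(F)F | intermediate
19 | 1-diazo-3-hexaprenylpent-3-en-2-one | CC=C(C/C=C(\C)CC/C=C(\C)CC/C=C(\C)CC/C=C(\C)CC/C=C(\C)CCC=C(C)C)C(=O)C=[N+]=[N-] | intermediate
20 | chloroacetaldehyde dimethyl acetal (2-chloro-1,1-dimethoxyethane) | COC(CCl)OC | starting material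
21 | sodium methoxyacetylide (not isolated) | [Na+].[C-]#COC | intermediate
22 | methoxyacetylene (methoxyethyne) | C#COC | intermediate
23 | 3-hexaprenylpenta-1,3-dien-1-one (vinylketene, not isolated) | CC=C(C/C=C(\C)CC/C=C(\C)CC/C=C(\C)CC/C=C(\C)CC/C=C(\C)CCC=C(C)C)C=C=O | intermediate
24 | 3-methoxy-4-(1-hexaprenylprop-1-en-1-yl)cyclobut-2-en-1-one (racemic, not isolated) | CC=C(C/C=C(\C)CC/C=C(\C)CC/C=C(\C)CC/C=C(\C)CC/C=C(\C)CCC=C(C)C)C1C(=O)C=C1OC | intermediate
25 | 3-methoxy-5-hexaprenylhepta-1,3,5-trien-1-one (dienylketene, not isolated) | CC=C(C/C=C(\C)CC/C=C(\C)CC/C=C(\C)CC/C=C(\C)CC/C=C(\C)CCC=C(C)C)C=C(OC)C=C=O | intermediate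
26 | 3-methoxy-6-methyl-5-hexaprenylcyclohexa-2,4-dien-1-one (racemic, not isolated) | CC1C(=O)C=C(OC)C=C1C/C=C(\C)CC/C=C(\C)CC/C=C(\C)CC/C=C(\C)CC/C=C(\C)CCC=C(C)C | intermediate
27 | 5-methoxy-2-methyl-3-hexaprenylphenol | COc1cc(O)c(C)c(C/C=C(\C)CC/C=C(\C)CC/C=C(\C)CC/C=C(\C)CC/C=C(\C)CCC=C(C)C)c1 | intermediate
28 | 2-methoxy-5-methyl-6-[(2E,6E,10E,14E,18E)-3,7,11,15,19,23-hexamethyltetracosa-2,6,10,14,18,22-hexaen-1-yl]cyclohexa-2,5-diene-1,4-dione (CHEBI:28711) | COC1=CC(=O)C(C)=C(C/C=C(\C)CC/C=C(\C)CC/C=C(\C)CC/C=C(\C)CC/C=C(\C)CCC=C(C)C)C1=O | target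

Total step count: 12. Longest linear sequence: 9 steps (1, 2, 3, 4, 5, 8, 9, 11, 12) from geranylgeraniol.

Steps most likely to fail:

Step 11. The photogenerated vinylketene could dimerise or be degraded by light before the volatile alkyne captures it, or the alkyne could polymerise under irradiation. The fallback sets out from diazo ketone 19: the Wolff rearrangement would be run in the presence of a large excess of 1,1-dimethoxyethene, a commercial, involatile ketenophile of the same polarity, so that the [2+2] adduct 3,3-dimethoxy-2-(1-hexaprenylprop-1-en-1-yl)cyclobutan-1-one F1 could be isolated. Elimination of methanol from F1 (Et3N, CH2Cl2, rt) would give cyclobutenone 24, where the route is rejoined, and heating at 80 °C in the dark should complete the ring opening and closure to phenol 27.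

Step 8. Aluminium could transfer methyl in place of the alkenyl group, the alane could attack the ketone of 14 or of the product, or the allyl–palladium intermediate could couple at its substituted end. The fallback sets out from alkyne 10: methylalumination as in step 8 and hydroxymethylation of alane 15 as in step 3 (n-BuLi, then (CH2O)n) would give all-E hexaprenol F2, and PBr3 would give all-E hexaprenyl bromide F3. F3 would C-alkylate the sodium salt of dimethyl (2-oxopropyl)phosphonate (NaH, THF) to give keto phosphonate F4, and a Horner–Wadsworth–Emmons reaction of F4 with acetaldehyde (Ba(OH)2, wet THF) would give enone 16, where the route is rejoined.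

Step 12. The nitroxyl radical could couple at the free ortho carbon (C6 of 27, between OH and OMe) and lead to an ortho-quinone, or the electron-rich aryloxyl radical could dimerise. The fallback sets out from phenol 27 and puts nitrogen on the para carbon by an ionic substitution with a strong para preference: azo coupling with 4-sulfobenzenediazonium chloride (aq. NaOH/THF, 0 °C) would give azo phenol F5, and reduction with Na2S2O4 would give 4-amino-5-methoxy-2-methyl-3-hexaprenylphenol F6. Oxidation of F6 with aqueous FeCl3 (two-phase with Et2O), with hydrolysis of the quinone imine in the same flask, would give quinone 28.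

**Further compounds**

F1 | step 11 | 3,3-dimethoxy-2-(1-hexaprenylprop-1-en-1-yl)cyclobutan-1-one (racemic) | CC=C(C/C=C(\C)CC/C=C(\C)CC/C=C(\C)CC/C=C(\C)CC/C=C(\C)CCC=C(C)C)C1C(=O)CC1(OC)OC
F2 | step 8 | (2E,6E,10E,14E,18E)-hexaprenol | OC/C=C(\C)CC/C=C(\C)CC/C=C(\C)CC/C=C(\C)CC/C=C(\C)CCC=C(C)C
F3 | step 8 | all-E hexaprenyl bromide | BrC/C=C(\C)CC/C=C(\C)CC/C=C(\C)CC/C=C(\C)CC/C=C(\C)CCC=C(C)C
F4 | step 8 | dimethyl [(5E,9E,13E,17E,21E)-6,10,14,18,22,26-hexamethyl-2-oxoheptacosa-5,9,13,17,21,25-hexaen-3-yl]phosphonate (racemic) | COP(=O)(OC)C(C/C=C(\C)CC/C=C(\C)CC/C=C(\C)CC/C=C(\C)CC/C=C(\C)CCC=C(C)C)C(C)=O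
F5 | step 12 | 4-{(E)-[4-hydroxy-2-methoxy-5-methyl-6-hexaprenylphenyl]diazenyl}benzenesulfonic acid | COc1cc(O)c(C)c(C/C=C(\C)CC/C=C(\C)CC/C=C(\C)CC/C=C(\C)CC/C=C(\C)CCC=C(C)C)c1/N=N/c1ccc(cc1)S(=O)(=O)O
F6 | step 12 | 4-amino-5-methoxy-2-methyl-3-hexaprenylphenol | COc1cc(O)c(C)c(C/C=C(\C)CC/C=C(\C)CC/C=C(\C)CC/C=C(\C)CC/C=C(\C)CCC=C(C)C)c1N
A1 | direct plan | (2E,6E)-farnesol | OC/C=C(\C)CC/C=C(\C)CCC=C(C)C
A2 | direct plan | (2E,6E)-farnesyl tert-butyldiphenylsilyl ether | CC(C)(C)[Si](c1ccccc1)(c1ccccc1)OC/C=C(\C)CC/C=C(\C)CCC=C(C)C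
A3 | direct plan | all-E hexaprenyl phenyl sulfone | O=S(=O)(C/C=C(\C)CC/C=C(\C)CC/C=C(\C)CC/C=C(\C)CC/C=C(\C)CCC=C(C)C)c1ccccc1
A4 | direct plan | 4,4,5-trimethoxy-2-methylcyclohexa-2,5-dien-1-one | COC1=CC(=O)C(C)=CC1(OC)OC
A5 | direct plan | 4,5-dimethoxy-2-methyl-3-[1-(phenylsulfonyl)hexaprenyl]phenol (racemic) | COc1cc(O)c(C)c(C(/C=C(\C)CC/C=C(\C)CC/C=C(\C)CC/C=C(\C)CC/C=C(\C)CCC=C(C)C)S(=O)(=O)c2ccccc2)c1OC
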